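**Plan**

- Cuts, in retrosynthetic order: (a) the seven O–Si bonds; (b) the C3–aryl bond joining the two dihydrobenzofurans (decarboxylative sp3–sp2 coupling); (c) the aryl–vinyl bond of the stilbene; (d) in the styryl-bearing half (fragment 1) the C3a–C3 bond, by expansion back to a chroman-4-one; (e) in the other half (fragment 2) the C2–C3 bond (carbene C–H insertion).
- Enabling feature: in fragment 1, O1, C2 with its 4-hydroxyphenyl group, C3 and the benzo ring (oxygen at C6, carbon at C4) are a ring-contracted 5,7,4'-trioxygenated flavanone and map atom for atom onto (2S)-naringenin. C3a is ortho to O1 and para to the C6 oxygen, so it is an electron-rich migrating carbon; the extruded flavanone C4 stays on C3 as a carboxylate and later leaves as CO2.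
- Forward order: naringenin → bis-silyl ether → C5 triflate → oxidative ring contraction (pyranone to dihydrofuran) → Suzuki styrylation → acid → redox-active ester. Separately: benzophenone hydrazone → carbene C–H insertion closes the second dihydrofuran → demethylation with C2 epimerisation → silylation. Then nickel-catalysed union and global desilylation.
- Stereochemistry: C2 of fragment 1 comes from the chiral pool and is kept through the contraction; C3 of fragment 1 is set by substrate control in the radical coupling (aryl enters anti to the C2 aryl group). C3 of fragment 2 is set by the chiral dirhodium catalyst and its C2 by equilibration to trans; the alkene geometry comes from the boron–Wittig reagent.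
- Locants: chromanone numbering for 1–4, 1-benzofuran numbering afterwards; TIPS = triisopropylsilyl.

Key step: step 3

Remark: (2S)-naringenin is taken as the enantiopure natural flavanone and is exposed only to weak amine bases and to acid, under which the pyranone ring should not open and C2 should not racemise.

**Route**

Step 1
Reactants: 1 (2S)-naringenin
Product: 2 (2S)-5-hydroxy-7-(OTIPS)-2-[4-(OTIPS)phenyl]chroman-4-one
Conditions: TIPSCl (2.2 equiv), imidazole, CH2Cl2/DMF, 0 °C to rt
Reagents that add atoms: triisopropylsilyl chloride, CC(C)[Si](Cl)(C(C)C)C(C)C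
Why: Chemoselective phenol silylation, in which the C5 hydroxyl stays free because it is hydrogen-bonded to the C4 carbonyl while the C7 and C4' phenols are silylated.

Step 2
Reactants: 2 bis-silyl ether
Product: 3 (2S)-4-oxo-7-(OTIPS)-2-[4-(OTIPS)phenyl]chroman-5-yl trifluoromethanesulfonate
Conditions: Tf2O, pyridine, CH2Cl2, 0 °C
Reagents that add atoms: trifluoromethanesulfonic anhydride, O=S(=O)(OS(=O)(=O)C(F)(F)F)C(F)(F)F
Why: O-Sulfonylation of the chelated C5 phenol turns the one oxygen that must become carbon into a cross-coupling handle that is inert to acid and to trivalent iodine.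

Step 3
Reactants: 3 flavanone triflate
Product: 5 methyl (2S,3S)-6-(OTIPS)-2-[4-(OTIPS)phenyl]-4-(trifluoromethylsulfonyloxy)-2,3-dihydro-1-benzofuran-3-carboxylate (2,3-trans), via enol ether 4 (not isolated)
Conditions: PhI(OAc)2 (1.3 equiv), H2SO4 (cat.), HC(OMe)3, 0 °C to rt
Reagents that add atoms: trimethyl orthoformate, COC(OC)OC
Why: In acidic trimethyl orthoformate ketone 3 should form its dimethyl ketal and lose methanol to enol ether 4; PhI(OAc)2 then adds to C3 on the face anti to the C2 aryl group while methanol returns to C4, and loss of iodobenzene is assisted by the ring-fusion carbon C4a, which shifts from C4 to C3 and leaves a dimethoxycarbenium ion that acetate demethylates to the ester. The closest known reaction type is the oxidative ring contraction of flavanones to trans-2-aryl-2,3-dihydrobenzofuran-3-carboxylates with trivalent iodine or thallium trinitrate, a 1,2-aryl shift of the semipinacol family. The dihydrofuran ring is not closed end to end but by contraction of the six-membered pyranone: the C4a–C3 bond forms through a bridged, phenonium-like three-centre transition state as the C4a–C4 bond breaks. C2 is not touched and keeps the (S) configuration of naringenin, and C3 is formed with inversion at the iodine-bearing carbon, which places the ester trans to the C2 aryl group (3S); this centre only has to serve until step 16, where it is re-set. The step needs migration of C4a in preference to the C2 aryl group (isoflavone pathway) and to plain dehydrogenation (flavone pathway); with iodine and aryl group both equatorial only the ring bond C4–C4a is antiperiplanar to C3–I, and C4a is electron-rich (ortho to the ring oxygen, para to the C7 silyloxy group), while the triflate and the aryl silyl ethers are spectators.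

Step 4
Reactants: 6 4-hydroxybenzaldehyde
Product: 7 4-(OTIPS)benzaldehyde
Conditions: TIPSCl, imidazole, CH2Cl2, rt
Reagents that add atoms: triisopropylsilyl chloride, CC(C)[Si](Cl)(C(C)C)C(C)C
Why: Standard imidazole-promoted phenol silylation gives the protected aldehyde for the styryl unit.

Step 5
Reactants: 7 4-(OTIPS)benzaldehyde; 8 bis(pinacolatoboryl)methane
Product: 10 (E)-2-{2-[4-(OTIPS)phenyl]ethenyl}-4,4,5,5-tetramethyl-1,3,2-dioxaborolane, via lithiated diborylmethane 9 (not isolated)
Conditions: 8, lithium 2,2,6,6-tetramethylpiperidide, THF, 0 °C; then 7, −78 °C to rt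
Reagents that add atoms: none
Why: Boron–Wittig olefination, in which the lithiated geminal diboronate adds to the aldehyde and eliminates a B–O unit to give the (E)-alkenyl boronate that fixes the stilbene geometry.

Step 6
Reactants: 5 aryl triflate ester; 10 (E)-alkenyl boronate
Product: 11 methyl (2S,3S)-6-(OTIPS)-2-[4-(OTIPS)phenyl]-4-{(E)-2-[4-(OTIPS)phenyl]ethenyl}-2,3-dihydro-1-benzofuran-3-carboxylate
Conditions: [1,1'-bis(diphenylphosphino)ferrocene]dichloropalladium Pd(dppf)Cl2 (5 mol %), K3PO4, dioxane/H2O, 70 °C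
Reagents that add atoms: none
Why: Suzuki–Miyaura coupling of the aryl triflate is stereoretentive at the alkene, and the phosphate base should spare the ester, the silyl ethers and the dihydrofuran ring, whose opening would be the reverse of a 5-endo-trig closure.

Step 7
Reactants: 11 methyl ester
Product: 12 (2S,3S)-6-(OTIPS)-2-[4-(OTIPS)phenyl]-4-{(E)-2-[4-(OTIPS)phenyl]ethenyl}-2,3-dihydro-1-benzofuran-3-carboxylic acid
Conditions: Me3SnOH, ClCH2CH2Cl, 80 °C; then cold 0.5 M HCl wash
Reagents that add atoms: trimethyltin hydroxide, C[Sn](C)(C)O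
Why: Neutral ester hydrolysis with trimethyltin hydroxide avoids hydroxide-mediated loss of the aryl silyl ethers and β-elimination of the ring oxygen.

Step 8
Reactants: 12 carboxylic acid
Product: 13 1,3-dioxoisoindolin-2-yl (2S,3S)-6-(OTIPS)-2-[4-(OTIPS)phenyl]-4-{(E)-2-[4-(OTIPS)phenyl]ethenyl}-2,3-dihydro-1-benzofuran-3-carboxylate
Conditions: N-hydroxyphthalimide, N,N'-diisopropylcarbodiimide, DMAP (cat.), CH2Cl2, rt
Reagents that add atoms: N-hydroxyphthalimide, ON1C(=O)c2ccccc2C1=O
Why: Carbodiimide (Steglich-type) esterification gives the redox-active ester that makes C3 a radical precursor.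

Step 9
Reactants: 14 5-bromo-2-hydroxy-3-methoxybenzaldehyde; 15 4-methoxybenzyl chloride
Product: 16 5-bromo-3-methoxy-2-[(4-methoxybenzyl)oxy]benzaldehyde
Conditions: K2CO3, DMF, 60 °C
Reagents that add atoms: none
Why: Williamson etherification installs the benzylic CH2 that is the later C–H insertion site and carries the future C2 aryl group of fragment 2.

Step 10
Reactants: 16 aldehyde; 17 3,5-dimethoxyphenylmagnesium chloride (THF solution)
Product: 18 {5-bromo-3-methoxy-2-[(4-methoxybenzyl)oxy]phenyl}(3,5-dimethoxyphenyl)methanol (racemic)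
Conditions: THF, −78 to 0 °C; then H2O
Reagents that add atoms: none
Why: Grignard 1,2-addition to the aldehyde at low temperature leaves the aryl bromide untouched, and the carbinol configuration is irrelevant because it is oxidised next.

Step 11
Reactants: 18 diaryl carbinol
Product: 19 {5-bromo-3-methoxy-2-[(4-methoxybenzyl)oxy]phenyl}(3,5-dimethoxyphenyl)methanone
Conditions: MnO2 (activated, excess), CH2Cl2, rt
Reagents that add atoms: none
Why: Activated manganese dioxide oxidises the doubly benzylic alcohol to the benzophenone.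

Step 12
Reactants: 19 benzophenone
Product: 20 hydrazone of 19 (E/Z mixture)
Conditions: N2H4·H2O, AcOH (cat.), EtOH, 80 °C
Reagents that add atoms: hydrazine, NN
Why: Acid-catalysed condensation with hydrazine gives the N-unsubstituted hydrazone, the precursor of a donor/donor diazo compound.

Step 13
Reactants: 20 hydrazone
Product: 22 (2S,3R)-5-bromo-3-(3,5-dimethoxyphenyl)-7-methoxy-2-(4-methoxyphenyl)-2,3-dihydro-1-benzofuran (2,3-cis), via diazo compound 21 (not isolated)
Conditions: MnO2, CH2Cl2, rt, filter; then dirhodium tetrakis[(R)-N-phthaloyl-(1-adamantyl)glycinate] Rh2(R-PTAD)4 (1 mol %), CH2Cl2, 0 °C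
Reagents that add atoms: none
Why: Dehydrogenation of the hydrazone gives the diaryldiazomethane, whose dirhodium donor/donor carbene undergoes concerted 1,5 C–H insertion into the benzylic C–H bond next to the ether oxygen to close the dihydrofuran with cis aryl groups, the chiral carboxylate ligands being expected to set C3 as (R) (the antipodal catalyst is at hand should the sense of induction prove opposite).

Step 14
Reactants: 22 cis tetramethyl ether
Product: 23 5-[(2R,3R)-5-bromo-7-hydroxy-2-(4-hydroxyphenyl)-2,3-dihydro-1-benzofuran-3-yl]benzene-1,3-diol (2,3-trans)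
Conditions: BBr3, CH2Cl2, −78 °C to rt; then H2O
Reagents that add atoms: none
Why: Lewis-acid ether cleavage removes the four methyl groups, and reversible ionisation of the C2–O bond to a para-quinone-methide-type benzylic cation should let C2 reclose to the thermodynamically preferred trans isomer while C3 is untouched.

Step 15
Reactants: 23 tetraphenol
Product: 24 (2R,3R)-5-bromo-7-(OTIPS)-3-[3,5-bis(OTIPS)phenyl]-2-[4-(OTIPS)phenyl]-2,3-dihydro-1-benzofuran
Conditions: TIPSCl, imidazole, DMF, 40 °C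
Reagents that add atoms: triisopropylsilyl chloride, CC(C)[Si](Cl)(C(C)C)C(C)C
Why: Exhaustive phenol silylation matches the protecting groups of fragment 1 and permits bromine–lithium exchange.

Step 16
Reactants: 24 aryl bromide (fragment 2); 13 redox-active ester (fragment 1)
Product: 27 heptakis(triisopropylsilyl) ether of the target, via aryllithium 25 (not isolated), via arylzinc chloride 26 (not isolated)
Conditions: 24, n-BuLi, THF, −78 °C; ZnCl2, −78 °C to rt; then 13, NiCl2·glyme (20 mol %), 4,4'-di-tert-butyl-2,2'-bipyridine (40 mol %), THF/DMF, rt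
Reagents that add atoms: none
Why: Nickel-catalysed decarboxylative Negishi-type arylation of a redox-active ester, in which single-electron reduction releases CO2 and a planar benzylic C3 radical that the arylnickel species should capture on the face anti to the C2 aryl group, so that reductive elimination sets the 2,3-trans (3S) centre.

Step 17
Reactants: 27 heptasilyl ether
Product: 28 CNP0172909.1
Conditions: Bu4NF, AcOH, THF, 0 °C to rt, argon
Reagents that add atoms: none
Why: Fluoride-mediated cleavage of the seven aryl silyl ethers, buffered with acetic acid, avoids both strong base on the air-sensitive polyphenol and the acid to which the styryl-substituted dihydrobenzofuran is sensitive.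

**Compound list**

1 | (2S)-naringenin, (2S)-5,7-dihydroxy-2-(4-hydroxyphenyl)chroman-4-one | O=C1C[C@@H](c2ccc(O)cc2)Oc2cc(O)cc(O)c12 | starting material
2 | (2S)-5-hydroxy-7-(OTIPS)-2-[4-(OTIPS)phenyl]chroman-4-one | O=C1C[C@@H](c2ccc(O[Si](C(C)C)(C(C)C)C(C)C)cc2)Oc2cc(O[Si](C(C)C)(C(C)C)C(C)C)cc(O)c12 | intermediate
3 | (2S)-4-oxo-7-(OTIPS)-2-[4-(OTIPS)phenyl]chroman-5-yl trifluoromethanesulfonate | O=C1C[C@@H](c2ccc(O[Si](C(C)C)(C(C)C)C(C)C)cc2)Oc2cc(O[Si](C(C)C)(C(C)C)C(C)C)cc(OS(=O)(=O)C(F)(F)F)c12 | intermediate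
4 | (2S)-4-methoxy-7-(OTIPS)-2-[4-(OTIPS)phenyl]-2H-chromen-5-yl trifluoromethanesulfonate (enol ether) | COC1=C[C@@H](c2ccc(O[Si](C(C)C)(C(C)C)C(C)C)cc2)Oc2cc(O[Si](C(C)C)(C(C)C)C(C)C)cc(OS(=O)(=O)C(F)(F)F)c12 | intermediate (not isolated)
5 | methyl (2S,3S)-6-(OTIPS)-2-[4-(OTIPS)phenyl]-4-(trifluoromethylsulfonyloxy)-2,3-dihydro-1-benzofuran-3-carboxylate | COC(=O)[C@H]1c2c(OS(=O)(=O)C(F)(F)F)cc(O[Si](C(C)C)(C(C)C)C(C)C)cc2O[C@@H]1c1ccc(O[Si](C(C)C)(C(C)C)C(C)C)cc1 | intermediate
6 | 4-hydroxybenzaldehyde | O=Cc1ccc(O)cc1 | starting material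
7 | 4-(triisopropylsilyloxy)benzaldehyde | O=Cc1ccc(O[Si](C(C)C)(C(C)C)C(C)C)cc1 | intermediate
8 | bis(pinacolatoboryl)methane, 2,2'-methylenebis(4,4,5,5-tetramethyl-1,3,2-dioxaborolane) | CC1(C)OB(CB2OC(C)(C)C(C)(C)O2)OC1(C)C | starting material
9 | lithio-bis(pinacolatoboryl)methane | [Li]C(B1OC(C)(C)C(C)(C)O1)B1OC(C)(C)C(C)(C)O1 | intermediate (not isolated)
10 | (E)-2-{2-[4-(OTIPS)phenyl]ethenyl}-4,4,5,5-tetramethyl-1,3,2-dioxaborolane | CC1(C)OB(/C=C/c2ccc(O[Si](C(C)C)(C(C)C)C(C)C)cc2)OC1(C)C | intermediate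
11 | methyl (2S,3S)-6-(OTIPS)-2-[4-(OTIPS)phenyl]-4-{(E)-2-[4-(OTIPS)phenyl]ethenyl}-2,3-dihydro-1-benzofuran-3-carboxylate | COC(=O)[C@H]1c2c(/C=C/c3ccc(O[Si](C(C)C)(C(C)C)C(C)C)cc3)cc(O[Si](C(C)C)(C(C)C)C(C)C)cc2O[C@@H]1c1ccc(O[Si](C(C)C)(C(C)C)C(C)C)cc1 | intermediate
12 | (2S,3S)-6-(OTIPS)-2-[4-(OTIPS)phenyl]-4-{(E)-2-[4-(OTIPS)phenyl]ethenyl}-2,3-dihydro-1-benzofuran-3-carboxylic acid | OC(=O)[C@H]1c2c(/C=C/c3ccc(O[Si](C(C)C)(C(C)C)C(C)C)cc3)cc(O[Si](C(C)C)(C(C)C)C(C)C)cc2O[C@@H]1c1ccc(O[Si](C(C)C)(C(C)C)C(C)C)cc1 | intermediate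
13 | 1,3-dioxoisoindolin-2-yl ester of 12 (N-acyloxyphthalimide) | O=C(ON1C(=O)c2ccccc2C1=O)[C@H]1c2c(/C=C/c3ccc(O[Si](C(C)C)(C(C)C)C(C)C)cc3)cc(O[Si](C(C)C)(C(C)C)C(C)C)cc2O[C@@H]1c1ccc(O[Si](C(C)C)(C(C)C)C(C)C)cc1 | intermediate
14 | 5-bromo-2-hydroxy-3-methoxybenzaldehyde | COc1cc(Br)cc(C=O)c1O | starting material
15 | 4-methoxybenzyl chloride | COc1ccc(CCl)cc1 | starting material
16 | 5-bromo-3-methoxy-2-[(4-methoxybenzyl)oxy]benzaldehyde | COc1ccc(COc2c(OC)cc(Br)cc2C=O)cc1 | intermediate
17 | 3,5-dimethoxyphenylmagnesium chloride | COc1cc(OC)cc([Mg]Cl)c1 | starting material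
18 | {5-bromo-3-methoxy-2-[(4-methoxybenzyl)oxy]phenyl}(3,5-dimethoxyphenyl)methanol (racemic) | COc1ccc(COc2c(OC)cc(Br)cc2C(O)c2cc(OC)cc(OC)c2)cc1 | intermediate
19 | {5-bromo-3-methoxy-2-[(4-methoxybenzyl)oxy]phenyl}(3,5-dimethoxyphenyl)methanone | COc1ccc(COc2c(OC)cc(Br)cc2C(=O)c2cc(OC)cc(OC)c2)cc1 | intermediate
20 | hydrazone of 19 | COc1ccc(COc2c(OC)cc(Br)cc2C(=NN)c2cc(OC)cc(OC)c2)cc1 | intermediate
21 | diazo{5-bromo-3-methoxy-2-[(4-methoxybenzyl)oxy]phenyl}(3,5-dimethoxyphenyl)methane | COc1ccc(COc2c(OC)cc(Br)cc2C(=[N+]=[N-])c2cc(OC)cc(OC)c2)cc1 | intermediate (not isolated)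
22 | (2S,3R)-5-bromo-3-(3,5-dimethoxyphenyl)-7-methoxy-2-(4-methoxyphenyl)-2,3-dihydro-1-benzofuran (cis) | Brc1cc(OC)c2c(c1)[C@@H](c1cc(OC)cc(OC)c1)[C@@H](c1ccc(OC)cc1)O2 | intermediate
23 | 5-[(2R,3R)-5-bromo-7-hydroxy-2-(4-hydroxyphenyl)-2,3-dihydro-1-benzofuran-3-yl]benzene-1,3-diol (trans) | Brc1cc(O)c2c(c1)[C@@H](c1cc(O)cc(O)c1)[C@H](c1ccc(O)cc1)O2 | intermediate
24 | (2R,3R)-5-bromo-7-(OTIPS)-3-[3,5-bis(OTIPS)phenyl]-2-[4-(OTIPS)phenyl]-2,3-dihydro-1-benzofuran | Brc1cc(O[Si](C(C)C)(C(C)C)C(C)C)c2c(c1)[C@@H](c1cc(O[Si](C(C)C)(C(C)C)C(C)C)cc(O[Si](C(C)C)(C(C)C)C(C)C)c1)[C@H](c1ccc(O[Si](C(C)C)(C(C)C)C(C)C)cc1)O2 | intermediate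
25 | 5-lithio analogue of 24 | [Li]c1cc(O[Si](C(C)C)(C(C)C)C(C)C)c2c(c1)[C@@H](c1cc(O[Si](C(C)C)(C(C)C)C(C)C)cc(O[Si](C(C)C)(C(C)C)C(C)C)c1)[C@H](c1ccc(O[Si](C(C)C)(C(C)C)C(C)C)cc1)O2 | intermediate (not isolated)
26 | 5-(chlorozincio) analogue of 24 | Cl[Zn]c1cc(O[Si](C(C)C)(C(C)C)C(C)C)c2c(c1)[C@@H](c1cc(O[Si](C(C)C)(C(C)C)C(C)C)cc(O[Si](C(C)C)(C(C)C)C(C)C)c1)[C@H](c1ccc(O[Si](C(C)C)(C(C)C)C(C)C)cc1)O2 | intermediate (not isolated)
27 | heptakis(triisopropylsilyl) ether of 28 | CC(C)[Si](C(C)C)(C(C)C)Oc1ccc(/C=C/c2cc(O[Si](C(C)C)(C(C)C)C(C)C)cc3c2[C@H](c2cc(O[Si](C(C)C)(C(C)C)C(C)C)c4c(c2)[C@@H](c2cc(O[Si](C(C)C)(C(C)C)C(C)C)cc(O[Si](C(C)C)(C(C)C)C(C)C)c2)[C@H](c2ccc(O[Si](C(C)C)(C(C)C)C(C)C)cc2)O4)[C@@H](c2ccc(O[Si](C(C)C)(C(C)C)C(C)C)cc2)O3)cc1 | intermediate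
28 | CNP0172909.1, 5-[(2R,3R)-7-hydroxy-5-[(2S,3S)-6-hydroxy-2-(4-hydroxyphenyl)-4-[(E)-2-(4-hydroxyphenyl)ethenyl]-2,3-dihydro-1-benzofuran-3-yl]-2-(4-hydroxyphenyl)-2,3-dihydro-1-benzofuran-3-yl]benzene-1,3-diol | Oc1ccc(/C=C/c2cc(O)cc3c2[C@H](c2cc(O)c4c(c2)[C@@H](c2cc(O)cc(O)c2)[C@H](c2ccc(O)cc2)O4)[C@@H](c2ccc(O)cc2)O3)cc1 | target

**Totals and risks**

Total steps: 17. Longest linear sequence: 9 steps (steps 9 to 17).

Step 3 (ring contraction). What may go wrong: competing 1,2-shift of the C2 aryl group or plain dehydrogenation of the pyranone, slow ketalisation next to the peri triflate, or acid-induced ionisation at C2 with erosion of enantiopurity. Fallback, from 3 and back at 5: the same C4a–C3 bond is made by a Wolff ring contraction. Deprotonation of 3 with LiN(SiMe3)2 in THF at −78 °C and acylation with 2,2,2-trifluoroethyl trifluoroacetate should give the 3-trifluoroacetyl ketone F1. Detrifluoroacetylative diazo transfer (methanesulfonyl azide, Et3N, MeCN) should give the 3-diazo-4-chromanone F2. Irradiation at 365 nm in MeOH/THF should extrude N2 with shift of C4a to the carbene carbon, and methanol capture of the ketene is expected to give mainly the cis ester F3 (protonation anti to the C2 aryl group). DBU in toluene should then equilibrate F3 to the trans ester 5.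

Step 16 (fragment union). What may go wrong: slow capture of the hindered benzylic radical, flanked by the C4 styryl and C2 aryl groups, so that reduction or dimerisation of the radical takes over; insufficient facial selectivity; consumption of the arylzinc reagent by homocoupling. Fallback, from 24 and 13 and back at 27: the aryl partner is changed from nucleophile to electrophile. Bromine–lithium exchange on 24 (n-BuLi, THF, −78 °C) and an iodine quench should give the aryl iodide F4. F4 is then joined to 13 by nickel-catalysed reductive cross-electrophile coupling (NiBr2·glyme, 4,4'-di-tert-butyl-2,2'-bipyridine, Zn dust, N,N-dimethylacetamide, rt). Here the aryl group enters by oxidative addition and fragment 2 is the limiting component.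

Step 13 (asymmetric C–H insertion). What may go wrong: insufficient enantiofacial control by the chiral catalyst with the doubly ortho-substituted diaryl carbene, or loss of the diazo compound to azine formation. Fallback, from 20 and back at 22: asymmetric catalysis is replaced by a racemic synthesis and separation of enantiomers. Oxidation with MnO2 and insertion with achiral Rh2(OAc)4 under slow addition should give the cis product as a racemate, that is 22 together with its (2R,3S) antipode F5. Preparative chromatography on a chiral stationary phase then delivers 22.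

Further compounds
F1 | step 3 | (2S)-4-oxo-3-(trifluoroacetyl)-7-(OTIPS)-2-[4-(OTIPS)phenyl]chroman-5-yl trifluoromethanesulfonate (C3 epimers/enol) | O=C1C(C(=O)C(F)(F)F)[C@@H](c2ccc(O[Si](C(C)C)(C(C)C)C(C)C)cc2)Oc2cc(O[Si](C(C)C)(C(C)C)C(C)C)cc(OS(=O)(=O)C(F)(F)F)c12
F2 | step 3 | (2R)-3-diazo-4-oxo-7-(OTIPS)-2-[4-(OTIPS)phenyl]chroman-5-yl trifluoromethanesulfonate (same spatial arrangement at C2 as in 3) | O=C1C(=[N+]=[N-])[C@@H](c2ccc(O[Si](C(C)C)(C(C)C)C(C)C)cc2)Oc2cc(O[Si](C(C)C)(C(C)C)C(C)C)cc(OS(=O)(=O)C(F)(F)F)c12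
F3 | step 3 | methyl (2S,3R)-6-(OTIPS)-2-[4-(OTIPS)phenyl]-4-(trifluoromethylsulfonyloxy)-2,3-dihydro-1-benzofuran-3-carboxylate (cis) | COC(=O)[C@@H]1c2c(OS(=O)(=O)C(F)(F)F)cc(O[Si](C(C)C)(C(C)C)C(C)C)cc2O[C@@H]1c1ccc(O[Si](C(C)C)(C(C)C)C(C)C)cc1
F4 | step 16 | (2R,3R)-5-iodo-7-(OTIPS)-3-[3,5-bis(OTIPS)phenyl]-2-[4-(OTIPS)phenyl]-2,3-dihydro-1-benzofuran | Ic1cc(O[Si](C(C)C)(C(C)C)C(C)C)c2c(c1)[C@@H](c1cc(O[Si](C(C)C)(C(C)C)C(C)C)cc(O[Si](C(C)C)(C(C)C)C(C)C)c1)[C@H](c1ccc(O[Si](C(C)C)(C(C)C)C(C)C)cc1)O2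
F5 | step 13 | (2R,3S)-5-bromo-3-(3,5-dimethoxyphenyl)-7-methoxy-2-(4-methoxyphenyl)-2,3-dihydro-1-benzofuran (antipode of 22) | Brc1cc(OC)c2c(c1)[C@H](c1cc(OC)cc(OC)c1)[C@H](c1ccc(OC)cc1)O2
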